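At late times the readings climb slowly, and they stand well short of the Z charged: L stood at 39.8 % in red at 20.0 h, 23.9 % in grey at 20.0 h and 31.2 % in teal at 12.0 h, while Z in teal read 0 % by 3.00 h. I therefore kept a ledger of Z, the limiting reagent.

the same everywhere: Z 0.20 M

| charge | J | X | remark | time |
|---|---|---|---|---|
| teal | 2 equiv | 2.5 equiv | run made earlier |  |
| red | 1.3 equiv | 2.5 equiv | run made earlier |  |
| grey | 3 equiv | 2.5 equiv | run made earlier |  |
| ochre | 2 equiv | 3.8 equiv | run made earlier |  |
| Thursday's | 2.00 equiv | 2.50 equiv (fed, over 8.0 h) | all else is in the flask from the start; the feed brings no volume worth counting | 20 h |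
| Saturday's | 2.00 equiv | 2.50 equiv | everything together at the start | 20 h |
| Tuesday's | 2.00 equiv (fed, over 8.0 h) | 2.50 equiv | all else is in the flask from the start; the feed brings no volume worth counting | 20 h |
| Monday's | 2.00 equiv | 2.50 equiv (in portions, 3, over 8.0 h) | first portion at the start, last at 8.0 h | 20 h |

| run | time / h | L / % | Z / % |
|---|---|---|---|
| teal | 1.00 | 4.0 | 12.1 |
| teal | 3.00 | 20.7 | 0 |
| teal | 6.00 | 26.9 | 1.5 |
| teal | 8.00 | 30.8 | 1.1 |
| teal | 12.0 | 31.2 | 3.7 |
| red | 4.00 | 19.6 | 0 |
| red | 8.00 | 35.3 | 0.6 |
| red | 12.0 | 36.6 | 0.3 |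
| red | 15.0 | 38.4 | 0 |
| red | 20.0 | 39.8 | 0.3 |
| grey | 4.00 | 21.1 | 0 |
| grey | 8.00 | 24.4 | 0.1 |
| grey | 12.0 | 23.6 | 0 |
| grey | 15.0 | 22.6 | 1.1 |
| grey | 20.0 | 23.9 | 0 |
| ochre | 1.50 | 15.3 | 1.0 |
| ochre | 3.00 | 25.9 | 0 |
| ochre | 6.00 | 34.3 | 0.6 |
| ochre | 10.0 | 36.6 | 0 |
| ochre | 20.0 | 36.5 | 0 |

(scatter of a reading: 1 percentage point)

- the analysis behind the earlier runs scatters by 1 percentage point, standard deviation
- steps under discussion: Z + X -> Q; X + J -> G; Q + G -> L; Z + G -> D

- the flask that comes out highest in amount of L, in percent of the Z charged, or "all alike" when all lie within 1.5 percentage points (Thursday's / Saturday's / Tuesday's / Monday's / all alike)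
- L at the end, in percent of the Z charged, Thursday's
- L at the end, in percent of the Z charged, Saturday's
- L at the end, in percent of the Z charged, Tuesday's
- L at the end, in percent of the Z charged, Monday's

Each Z has two exits: through Q, which G turns into L, or straight into D by taking a G. As a rough approximation I charged one Z to each G made, although teal's reading of 4.0 % L beside 12.1 % Z at 1.00 h shows that some G reaches Q while Z stands. In these books D forms at the rate of X + J and Q at the rate of Z + X, and [X] cancels from the split: D per Q equals r[J]/[Z], where r is an effective selectivity factor, to be read from the runs.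

Integrating this until Z is gone, with J all in from the start and j its equivalents, closes the books simply if r is 0.5: D takes j/(1+j) of the Z charged, and I call this the toll 66.7 %. The remainder, 33.3 %, is the entry for L. I read that r from the runs, where the same rule gives 43.5 % for red and 25.0 % for grey.

With [X] cancelled, my reckoning put Saturday's, Thursday's and Monday's all at 33.3 %. It gave no number for Tuesday's, where J is not in from the start. The forecast differed slightly: 33 % for Saturday's, 31 % for Thursday's and 32 % for Monday's. It set Tuesday's at 78 % and named Tuesday's highest, reasoning that “Feeding J lets Z become Q first”.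

Tuesday's came out highest at 75.8 %, above Saturday's 30.4 %, Monday's 22.7 % and Thursday's 22.5 %.

    Z + X → Q (k = 1.70 /M/h)
    X + J → G (k = 2.16 /M/h)
    Q + G → L (k = 3.55 /M/h)
    Z + G → D (k = 28.1 /M/h)

Against the toll of 66.7 %, D ended at 69.6 % in Saturday's but 77.4 % in Thursday's, so slow X moved the split although [X] had cancelled from my rule. At 5.36 h in Thursday's, Z was going into D at 7.3 times its rate into Q.

On Thursday's flask with 0.500 equiv of J, the toll gives D 33.3 %, leaving J for 16.7 % of L. The computed flask holds D 36.9 %, L 12.9 % and Q 50.2 %.

The runs come from a simulation from invented constants, noise included.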